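The rate constants belong to no real substance; the run is a simulation.

Start with the easy step: add the four steps and every catalyst form cancels, leaving substrate plus partner giving product.

    catalyst intermediate C ⇌ free catalyst + product (K1 = 0.040 M, k1 = 0.619 min⁻¹)
    partner + catalyst intermediate A ⇌ catalyst intermediate B (K2 = 100 M⁻¹, k2 = 127 M⁻¹ min⁻¹)
    substrate + free catalyst ⇌ catalyst intermediate A (K3 = 6.36 M⁻¹, k3 = 18.3 M⁻¹ min⁻¹)
    catalyst intermediate B ⇌ catalyst intermediate C (K4 = 1.1, k4 = 0.572 min⁻¹)

substrate 0.050 M (fed, over 12 h); partner 0.950 equiv; free catalyst 0.33 mol%; time 15 d

- the state of affairs at 15 d: stopped, and by what, or still going (no working catalyst is left / the partner has run out first / forward and back rates have come level / all of the substrate has reacted / it is still moving)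
- share of the substrate used up at 15 d
- product at 15 d, in percent of the substrate charged

- the reaction counts as stopped when no species that holds the substrate changes by six tenths of a point or more over the second half of the time
- run time (flask): 15 d

The overall equilibrium constant is therefore the product of the four constants, 28.0 M⁻¹. Multiply it by the substrate charge and you have the number to carry, the equilibrium number G, here 1.40.

Now turn the question round: what would have to be true for this flask not to end with forward and back rates level? It could still be moving at 15 d. But with the whole catalyst charge free, the forward capture of substrate has a half-life of 0.159 d, far shorter than the run, and about 94.3 of these fit into it.

Or the partner could run out, since its charge caps product at 95.0% of the substrate charged. Let x be product as a share of the substrate charged. At the level point, x divided by the substrate left and by the partner left, both as shares of that charge, equals G. Near the cap the partner left shrinks towards nothing, so G has to be large. Even half the substrate as product asks for G of 2.22, and this flask has less. Solving gives x = 42.4%, below the cap. That is thermodynamic control, and your reckoning counts no substrate held on the catalyst.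

The forecast is that forward and back rates have come level, with 42.5% used up and 42.3% as product, and it says “nothing deactivates the catalyst or runs out first”. The simulation finds that forward and back rates have come level, with 42.5% used up and 42.3% as product.

In this flask the half-life of substrate by the forward capture step alone, read at 0.763 d, is 0.37 d, far shorter than the 15 d of the run. Product already reads 42.3% at 7.50 d and the same at 15.0 d, with substrate still holding more. The two hold the same at 1.59 times the substrate, where G is 2.23. The neighbour with 0.12 M of substrate has G of 3.36, which puts x at 56.4%, and that flask ends with 56.3% product.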